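**Remark on the chemistry (assumptions).** The SMILES is read as epiafzelechin-(4β→8)-epiafzelechin-(4β→8)-4′-O-methyl-epigallocatechin. (−)-Epigallocatechin 9 is taken as a commercial starting material. Compound 12 is isolated and used as a mixture of C4 epimers, which does not matter because both ionise to the same cation. In step 8 ethanol is a co-solvent: the ethoxy groups of 8 and 12 exchange with it without net uptake, so the step is balanced as 8 → 12 + ethanol.

## Analysis of the target

Target 15 is a linear B-type proanthocyanidin trimer of three 2-aryl-chroman-3-ol (flavan-3-ol) units: the top and middle units are (−)-epiafzelechin (4-hydroxyphenyl B-ring, phloroglucinol A-ring) and the bottom unit is 4′-O-methyl-(−)-epigallocatechin (3,5-dihydroxy-4-methoxyphenyl B-ring). There are eight stereocentres: every unit is 2R,3R (2,3-cis), and both interflavan carbons are 4β, trans to the neighbouring 3-OH (CIP 4R in the top unit and 4S in the middle unit, the same spatial arrangement). The feature the route exploits is C4 of the top unit and C4 of the middle unit: each is a methine at the aldehyde oxidation level that is bonded to two phloroglucinol carbons, C4a of its own A-ring and C8 of the A-ring of the next unit. The two chain-extender units are identical, so one building block can serve both. The molecule carries ten free phenols and three secondary alcohols. It is prone to air oxidation, to acid cleavage of the interflavan bonds and to base-induced epimerisation at C2. The hard points are the C8 versus C6 site selectivity, control of chain length, the 4β configuration, the single methyl ether on the pyrogallol ring, and the scarcity of the 2,3-cis epiafzelechin unit, which is needed twice.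

## Retrosynthetic reasoning

15 from 14. All phenols and the two extender 3-OH groups are carried as benzyl ethers, so the last step is one hydrogenolysis. This leaves only neutral, reductive conditions for the free polyphenol.

14 from 13 and 12. The interflavan bond between C4 of the top unit and C8 of the middle unit is cut. Forward, a silyl triflate must ionise the C4–OEt bond of the 4-ethoxyflavan 12 and C8 of the upper unit of 13 must attack the cation trans to the C3 oxygen.

13 from 12 and 11. The same bond type is cut between the middle and the bottom unit. Because the two extender units are identical, the single electrophile 12 serves both couplings. Forward, the monomeric terminal unit 11 is the nucleophile.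

12 from 8. The second arene bond of C4, the ring bond C4–C4a, is cut. This opens the pyran ring and leaves the open-chain diethyl acetal 8, which already holds C2 and C3 with the correct configuration and the A-ring as an aryl ether. Forward, acid must ionise the acetal and the tethered arene must close the ring onto the oxocarbenium carbon. The cut is placed here because C4 is then introduced directly at the aldehyde level, with the leaving group for the couplings already in place. The flavan ring never has to be built at the CH2 level and oxidised again.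

8 from 7, and 7 from 5 and 6. The C3 oxygen is benzylated last. The aryl ether bond O1–C2 is cut between phenol 6 and the benzylic carbon of the cis-epoxide 5. An SN2 opening with inversion turns the cis-epoxide into the syn (threo) aryloxy alcohol, which is the open-chain form of a 2,3-cis flavan. The acetal-bearing epoxide carbon is deactivated towards substitution, so the regiochemistry is set by the substrate.

5 from 4, 3, 1 and 2. Both stereocentres of the extender unit come from one catalytic asymmetric epoxidation of the Z-alkene 4. A cis-disubstituted aryl alkene is the best substrate class for Mn–salen catalysts. The alkene comes from semi-hydrogenation of alkyne 3, and 3 from cross-coupling of aryl iodide 1 with the acetal-bearing alkyne 2.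

11 from 10 and 9. The terminal unit is not built de novo. Its skeleton and both stereocentres are taken from 9. The methyl ether is placed on the most acidic phenol (4′-OH, flanked by two hydroxyls) to give 10. The four remaining phenols are then benzylated, leaving C8 as the nucleophilic carbon.

## Alternatives that were turned down

Alternative 1: The textbook route. Both C4–C8 bonds are cut one at a time between preformed flavan monomers. Forward, (−)-epiafzelechin A1 is benzylated at its phenols, acetylated at the 3-OH and oxidised at C4 (DDQ, 2-ethoxyethanol) to the 4-alkoxy electrophile A2. A2 is coupled under Lewis acid first with 11 and then with the product of that coupling. It was turned down because A1 is a scarce isolate needed twice. A de novo route to its 2,3-cis skeleton (diarylpropene, dihydroxylation, cyclisation to the 2,3-trans flavan, oxidation–reduction to cis) costs about twice the steps that lead to 12. C4 would also pass CH2 → CH(OR) → CH(Ar), a redox detour per unit that the chosen route avoids.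

Alternative 2: C4–C8 bond by carbonyl addition. Forward, benzylated A1 is oxidised to the 4-ketone A3; C8 of the lower unit (after bromination and halogen–metal exchange of 11) adds to the ketone, and the tertiary benzylic oxygen is removed by ionic reduction. It was turned down on mechanism: the hydride enters the C4 cation on the face anti to the C2 aryl and C3 oxygen, which pushes the aryl group to the α face and gives the 3,4-cis (4α) linkage. It also adds bromination, metalation and two redox operations per bond, and exposes the epimerisable α-alkoxy ketone to an aryllithium.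

Alternative 3: Union at the anthocyanidin oxidation level. Forward, C8 of 11 adds to C4 of the achiral flavylium salt A4, and the C2=C3 enol ether of the adduct is then reduced. It was turned down because C4 is formed without control (planar achiral cation). The later syn addition of hydrogen anti to the C4 aryl group puts the C2 aryl, the C3 oxygen and the C4 aryl all on one face (2,3-cis-3,4-cis). Three stereocentres per unit would therefore be wrong or uncontrolled.

Key step: step 8

## Route

Step 1
Reactants: 1 1-(benzyloxy)-4-iodobenzene; 2 3,3-diethoxyprop-1-yne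
Product: 3 1-(benzyloxy)-4-(3,3-diethoxyprop-1-yn-1-yl)benzene
Conditions: PdCl2(PPh3)2 (2 mol%), CuI (4 mol%), Et3N, THF, rt
Reagents that add atoms: none
Why: Sonogashira coupling of an aryl iodide with a terminal alkyne at room temperature; acetal and benzyl ether are inert.

Step 2
Reactants: 3 1-(benzyloxy)-4-(3,3-diethoxyprop-1-yn-1-yl)benzene
Product: 4 1-(benzyloxy)-4-[(1Z)-3,3-diethoxyprop-1-en-1-yl]benzene
Conditions: H2 (1 atm), Lindlar catalyst, quinoline, EtOAc, rt
Reagents that add atoms: none
Why: Lindlar semi-hydrogenation adds hydrogen syn to the alkyne and should give the Z-alkene; the poisoned catalyst spares the benzyl ether.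

Step 3
Reactants: 4 1-(benzyloxy)-4-[(1Z)-3,3-diethoxyprop-1-en-1-yl]benzene
Product: 5 (2S,3S)-2-[4-(benzyloxy)phenyl]-3-(diethoxymethyl)oxirane (cis)
Conditions: (S,S)-Mn(salen)Cl (Jacobsen catalyst, 5 mol%), 4-phenylpyridine N-oxide (20 mol%), aq. NaOCl (pH 11.3), CH2Cl2, 0 °C; filtration through Et3N-deactivated silica
Reagents that add atoms: sodium hypochlorite, [Na+].[O-]Cl
Why: Jacobsen–Katsuki epoxidation of a cis-disubstituted aryl alkene, the best substrate class for this catalyst; both stereocentres are set here by the catalyst, the (S,S) enantiomer being chosen by analogy with cis-β-methylstyrene and cis-cinnamates.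

Step 4
Reactants: 5 (2S,3S)-2-[4-(benzyloxy)phenyl]-3-(diethoxymethyl)oxirane; 6 3,5-bis(benzyloxy)phenol
Product: 7 (2S,3R)-3-[3,5-bis(benzyloxy)phenoxy]-3-[4-(benzyloxy)phenyl]-1,1-diethoxypropan-2-ol
Conditions: 6 (1.3 equiv), Cs2CO3 (0.3 equiv), DMF, 70 °C
Reagents that add atoms: none
Why: Base-mediated SN2 opening of the epoxide by the phenoxide at the benzylic carbon with inversion (the acetal-bearing carbon is deactivated towards substitution) should turn the cis-epoxide into the syn aryloxy alcohol; a polar aprotic solvent favours O- over C-alkylation.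

Step 5
Reactants: 7 (2S,3R)-3-[3,5-bis(benzyloxy)phenoxy]-3-[4-(benzyloxy)phenyl]-1,1-diethoxypropan-2-ol
Product: 8 (2S,3R)-2-(benzyloxy)-3-[3,5-bis(benzyloxy)phenoxy]-3-[4-(benzyloxy)phenyl]propanal diethyl acetal
Conditions: NaH, BnBr, Bu4NI (cat.), THF/DMF, 0 °C → rt
Reagents that add atoms: benzyl bromide, BrCc1ccccc1
Why: Williamson etherification of the secondary alcohol; no stereocentre is touched and the substrate has no base-labile group.

Step 6
Reactants: 9 (−)-epigallocatechin
Product: 10 4′-O-methyl-(−)-epigallocatechin
Conditions: K2CO3 (1.0 equiv), MeI (1.05 equiv), DMF, 0 °C → rt, argon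
Reagents that add atoms: iodomethane, CI
Why: Acidity-guided Williamson mono-methylation: the 4′-OH, flanked by two hydroxyls, is the most acidic phenol, so one equivalent of weak base should form mainly its phenolate; the same bias gives 4-O-alkyl gallates.

Step 7
Reactants: 10 4′-O-methyl-(−)-epigallocatechin
Product: 11 5,7,3′,5′-tetra-O-benzyl-4′-O-methyl-(−)-epigallocatechin
Conditions: BnBr (4.4 equiv), K2CO3, DMF, rt
Reagents that add atoms: benzyl bromide, BrCc1ccccc1
Why: Williamson benzylation of the four remaining phenols; carbonate does not deprotonate the 3-OH, and the capped 4′-oxygen blocks the quinone-methide pathway for C2 epimerisation.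

Step 8
Reactants: 8 (2S,3R)-2-(benzyloxy)-3-[3,5-bis(benzyloxy)phenoxy]-3-[4-(benzyloxy)phenyl]propanal diethyl acetal
Product: 12 (2R,3R)-3,5,7-tris(benzyloxy)-2-[4-(benzyloxy)phenyl]-4-ethoxychromane (3,5,7,4′-tetra-O-benzyl-4-ethoxy-epiafzelechin, both C4 epimers)
Conditions: CSA (0.2 equiv), CH2Cl2/EtOH 4:1 (0.02 M), 3 Å MS, 40 °C; Et3N quench; chromatography on Et3N-deactivated silica
Reagents that add atoms: none
Why: The acid ionises the diethyl acetal of 8 to an α-benzyloxy oxocarbenium ion, an ortho carbon of its own 3,5-bis(benzyloxy)phenoxy ring attacks it in an intramolecular Friedel–Crafts alkylation, and loss of the ring proton gives 12. The closest known reaction types are the acid-mediated acetal–arene cyclisations of aryloxy-alkanal acetals onto the aryl ether ring (benzofurans from aryloxyacetaldehyde acetals, 4-alkoxychromans from 3-aryloxypropanal acetals) and the Pomeranz–Fritsch–Bobbitt closure of aminoacetals to 4-alkoxytetrahydroisoquinolines. The pyran ring closes by C4–C4a bond formation, 6-exo-trig at the oxocarbenium carbon, through a chair-like transition state with the C2 aryl group equatorial. C2 and C3 come unchanged from 8, since no bond to either is broken, and the new C4 centre forms as a mixture of epimers, which is harmless because both give the same cation in steps 9 and 10. Regioselectivity is secured by the substrate: the two ortho carbons of the ring are equivalent and the para carbon cannot reach the tethered cation. The step must stop at the 4-ethoxy stage although 12 ionises more easily than 8; ethanol as co-solvent captures the flavan-4-yl cation far faster than any arene and only regenerates 12, whereas the C–C closure is irreversible, so the material should funnel into 12. Ring closure must also beat intermolecular arylation of the oxocarbenium ion, which the high effective molarity of the tethered trioxygenated arene and the dilution should secure.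

Step 9
Reactants: 12 (2R,3R)-3,5,7-tris(benzyloxy)-2-[4-(benzyloxy)phenyl]-4-ethoxychromane; 11 5,7,3′,5′-tetra-O-benzyl-4′-O-methyl-(−)-epigallocatechin
Product: 13 3,5,7,4′-tetra-O-benzyl-epiafzelechin-(4β→8)-5,7,3′,5′-tetra-O-benzyl-4′-O-methyl-epigallocatechin
Conditions: 11 (3 equiv), TMSOTf (0.3 equiv), 4 Å MS, CH2Cl2, −78 → −40 °C, slow addition of 12; Et3N quench
Reagents that add atoms: none
Why: Lewis-acid coupling of a 4-alkoxyflavan with a flavan-3-ol nucleophile, the standard interflavan bond formation of benzyl-protected proanthocyanidins: TMSOTf ionises the C4–OEt bond of either epimer of 12 to the 5,7,8a-trioxygenated flavan-4-yl cation, which C8 of 11 (the preferred site of 5,7-di-O-benzyl flavan-3-ols) captures. The new C4 centre is set by substrate control, the nucleophile entering pseudo-axially anti to the C3 benzyloxy and the C2 aryl group, which gives the 3,4-trans (4β) linkage; the excess of 11 suppresses over-extension and is recovered.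

Step 10
Reactants: 12 (2R,3R)-3,5,7-tris(benzyloxy)-2-[4-(benzyloxy)phenyl]-4-ethoxychromane; 13 3,5,7,4′-tetra-O-benzyl-epiafzelechin-(4β→8)-5,7,3′,5′-tetra-O-benzyl-4′-O-methyl-epigallocatechin
Product: 14 3,5,7,4′-tetra-O-benzyl-epiafzelechin-(4β→8)-3,5,7,4′-tetra-O-benzyl-epiafzelechin-(4β→8)-5,7,3′,5′-tetra-O-benzyl-4′-O-methyl-epigallocatechin
Conditions: 13 (2 equiv), TMSOTf (0.3 equiv), 4 Å MS, CH2Cl2, −78 → −30 °C, slow addition of 12; Et3N quench
Reagents that add atoms: none
Why: The same Lewis-acid 4-alkoxyflavan coupling as in step 9, now with C8 of the upper unit of 13 as nucleophile, the only free phloroglucinol carbon next to a ring oxygen, whereas both C6 positions lie between two benzyloxy groups and the lower one is further shielded by the C8 flavanyl group. The new C4 is again set anti to its C3 and C2 substituents (4β), and the excess of 13 is recovered.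

Step 11
Reactants: 14 3,5,7,4′-tetra-O-benzyl-epiafzelechin-(4β→8)-3,5,7,4′-tetra-O-benzyl-epiafzelechin-(4β→8)-5,7,3′,5′-tetra-O-benzyl-4′-O-methyl-epigallocatechin
Product: 15 epiafzelechin-(4β→8)-epiafzelechin-(4β→8)-4′-O-methyl-epigallocatechin (target)
Conditions: H2 (1 atm), Pd(OH)2/C, THF/MeOH/H2O, rt; filtration under argon, Sephadex LH-20, lyophilisation
Reagents that add atoms: none
Why: Global hydrogenolysis of the twelve benzyl ethers under neutral conditions, the standard last step for benzyl-protected procyanidin oligomers; the ring C2–O bonds, the interflavan bonds and the methyl ether should stay intact and no stereocentre is touched.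

## Compound list

1 | 1-(benzyloxy)-4-iodobenzene | Ic1ccc(OCc2ccccc2)cc1 | starting material
2 | 3,3-diethoxyprop-1-yne | C#CC(OCC)OCC | starting material
3 | 1-(benzyloxy)-4-(3,3-diethoxyprop-1-yn-1-yl)benzene | CCOC(OCC)C#Cc1ccc(OCc2ccccc2)cc1 | intermediate
4 | 1-(benzyloxy)-4-[(1Z)-3,3-diethoxyprop-1-en-1-yl]benzene | CCOC(OCC)/C=C\c1ccc(OCc2ccccc2)cc1 | intermediate
5 | (2S,3S)-2-[4-(benzyloxy)phenyl]-3-(diethoxymethyl)oxirane (cis) | CCOC(OCC)[C@H]1O[C@H]1c1ccc(OCc2ccccc2)cc1 | intermediate
6 | 3,5-bis(benzyloxy)phenol | Oc1cc(OCc2ccccc2)cc(OCc2ccccc2)c1 | starting material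
7 | (2S,3R)-3-[3,5-bis(benzyloxy)phenoxy]-3-[4-(benzyloxy)phenyl]-1,1-diethoxypropan-2-ol | CCOC(OCC)[C@@H](O)[C@H](Oc1cc(OCc2ccccc2)cc(OCc2ccccc2)c1)c1ccc(OCc2ccccc2)cc1 | intermediate
8 | (2S,3R)-2-(benzyloxy)-3-[3,5-bis(benzyloxy)phenoxy]-3-[4-(benzyloxy)phenyl]propanal diethyl acetal | CCOC(OCC)[C@@H](OCc1ccccc1)[C@H](Oc1cc(OCc2ccccc2)cc(OCc2ccccc2)c1)c1ccc(OCc2ccccc2)cc1 | intermediate
9 | (−)-epigallocatechin | Oc1c(O)cc([C@H]2Oc3c(c(O)cc(O)c3)C[C@H]2O)cc1O | starting material
10 | 4′-O-methyl-(−)-epigallocatechin | COc1c(O)cc([C@H]2Oc3c(c(O)cc(O)c3)C[C@H]2O)cc1O | intermediate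
11 | 5,7,3′,5′-tetra-O-benzyl-4′-O-methyl-(−)-epigallocatechin | COc1c(OCc2ccccc2)cc([C@H]2Oc3c(c(OCc4ccccc4)cc(OCc4ccccc4)c3)C[C@H]2O)cc1OCc1ccccc1 | intermediate
12 | (2R,3R)-3,5,7-tris(benzyloxy)-2-[4-(benzyloxy)phenyl]-4-ethoxychromane (3,5,7,4′-tetra-O-benzyl-4-ethoxy-epiafzelechin, both C4 epimers) | CCOC1c2c(OCc3ccccc3)cc(OCc3ccccc3)cc2O[C@H](c2ccc(OCc3ccccc3)cc2)[C@@H]1OCc1ccccc1 | intermediate
13 | 3,5,7,4′-tetra-O-benzyl-epiafzelechin-(4β→8)-5,7,3′,5′-tetra-O-benzyl-4′-O-methyl-epigallocatechin | COc1c(OCc2ccccc2)cc([C@H]2Oc3c(c(OCc4ccccc4)cc(OCc4ccccc4)c3[C@H]3c4c(OCc5ccccc5)cc(OCc5ccccc5)cc4O[C@H](c4ccc(OCc5ccccc5)cc4)[C@@H]3OCc3ccccc3)C[C@H]2O)cc1OCc1ccccc1 | intermediate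
14 | 3,5,7,4′-tetra-O-benzyl-epiafzelechin-(4β→8)-3,5,7,4′-tetra-O-benzyl-epiafzelechin-(4β→8)-5,7,3′,5′-tetra-O-benzyl-4′-O-methyl-epigallocatechin | COc1c(OCc2ccccc2)cc([C@H]2Oc3c(c(OCc4ccccc4)cc(OCc4ccccc4)c3[C@H]3c4c(OCc5ccccc5)cc(OCc5ccccc5)c([C@H]5c6c(OCc7ccccc7)cc(OCc7ccccc7)cc6O[C@H](c6ccc(OCc7ccccc7)cc6)[C@@H]5OCc5ccccc5)c4O[C@H](c4ccc(OCc5ccccc5)cc4)[C@@H]3OCc3ccccc3)C[C@H]2O)cc1OCc1ccccc1 | intermediate
15 | epiafzelechin-(4β→8)-epiafzelechin-(4β→8)-4′-O-methyl-epigallocatechin (CNP0146516.1) | COc1c(O)cc([C@H]2Oc3c(c(O)cc(O)c3[C@H]3c4c(O)cc(O)c([C@H]5c6c(O)cc(O)cc6O[C@H](c6ccc(O)cc6)[C@@H]5O)c4O[C@H](c4ccc(O)cc4)[C@@H]3O)C[C@H]2O)cc1O | target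

## Step count and risk

Total step count: 11. Longest linear sequence: 9 (steps 1–5, 8, 9, 10, 11). Steps 6 and 7 form the second branch, which joins at step 9, and electrophile 12 is used twice.

Least certain steps:

Step 8 (key step). Recapture of the oxocarbenium ion by ethanol may make the ring closure so slow that acid solvolysis of the p-alkoxybenzylic C2–O aryl ether bond competes. C3 may epimerise through loss of its proton to an enol ether. Ethanol may be eliminated across C3–C4 towards a flav-3-ene, and self-arylation of the flavan-4-yl cation may set in if ethanol is depleted. Fallback: it sets out from no numbered compound, its starting material being purchased (−)-epiafzelechin A1, and it comes back at 12. A1 is per-benzylated (NaH, BnBr, DMF, 0 °C) to 3,5,7,4′-tetra-O-benzyl-(−)-epiafzelechin F1. DDQ with ethanol in CH2Cl2 then oxidises the benzylic C4–H and should give the 4β-ethoxy epimer of 12, which enters steps 9 and 10 unchanged. The ring is thus taken from the chiral pool and C4 is functionalised by oxidation instead of being introduced with the ring closure.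

Step 9. Attack may occur at C6 instead of C8 of 11, the chain may over-extend because product 13 is itself a nucleophile, and the facial selectivity at C4 may be incomplete. Fallback, setting out from 12 and coming back at 13 (thiophilic activation of a stable thioether donor instead of oxophilic catalysis): benzyl mercaptan and BF3·OEt2 in CH2Cl2 convert 12 into 3,5,7,4′-tetra-O-benzyl-4β-(benzylsulfanyl)epiafzelechin F2. AgBF4 in THF then activates the sulfur of F2 in the presence of 11 under near-neutral conditions and should give 13.

Step 10. Attack may occur at a C6 position of 13, the chain may over-extend to a tetramer, and the hindered dimeric nucleophile may react so slowly that self-condensation of the cation from 12 takes over. Fallback, setting out from 12 and coming back at 14 (top-down 2+1 assembly with orthogonal activation, which replaces steps 9 and 10): TMSOTf couples 12 with an excess of F2 from the previous fallback, whose thioether is not ionised by the oxophilic acid at −78 °C, to give the top–middle dimer thioether 3,5,7,4′-tetra-O-benzyl-epiafzelechin-(4β→8)-3,5,7,4′-tetra-O-benzyl-4β-(benzylsulfanyl)epiafzelechin F3. AgBF4 in THF then activates the sulfur of F3 in the presence of 11, so that the last bond forms at the only strongly nucleophilic C8 and gives 14.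

Step 3. Enantioselectivity may erode and cis-to-trans leakage may occur through the radical intermediate that the p-alkoxyphenyl group stabilises. The electron-rich epoxide may also rearrange under acid on isolation. Fallback, setting out from 4 and coming back at 7 (stereospecific racemic epoxidation plus resolution instead of asymmetric catalysis): dimethyldioxirane in acetone at 0 °C gives the racemic cis-epoxide rac-cis-2-[4-(benzyloxy)phenyl]-3-(diethoxymethyl)oxirane F4 without leakage. Phenoxide opening as in step 4 gives the racemic syn aryloxy alcohol rac-syn-3-[3,5-bis(benzyloxy)phenoxy]-3-[4-(benzyloxy)phenyl]-1,1-diethoxypropan-2-ol F5. Preparative chromatography on a chiral stationary phase delivers 7.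

Step 4. The ambident phenoxide may C-alkylate, substitution at the hindered cis-epoxide may be slow enough for thermal decomposition to compete, and partial ionisation at the p-alkoxybenzylic carbon may erode the syn relationship. Fallback, setting out from 5 and coming back at 8 (the aryl–oxygen bond is formed at the aryl carbon with retention at the carbinol): sodium allyloxide in allyl alcohol opens 5 at the benzylic carbon with inversion to the allyl ether alcohol (2S,3R)-3-(allyloxy)-3-[4-(benzyloxy)phenyl]-1,1-diethoxypropan-2-ol F6. NaH/BnBr gives the allyl benzyl diether 1-[(1R,2S)-1-(allyloxy)-2-(benzyloxy)-3,3-diethoxypropyl]-4-(benzyloxy)benzene F7. Pd(PPh3)4 with sodium p-toluenesulfinate removes the allyl group to give the benzylic alcohol (1R,2S)-2-(benzyloxy)-1-[4-(benzyloxy)phenyl]-3,3-diethoxypropan-1-ol F8. Pd-catalysed C–O coupling of F8 with 1,3-bis(benzyloxy)-5-bromobenzene (bulky biarylphosphine ligand, NaOt-Bu) gives 8.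

Step 6. Alkylation may be poorly selective among the six hydroxyls (A-ring phenols, over-methylation), and the pyrogallol phenolate may be oxidised by air. Fallback, setting out from 9 and coming back at 10 (differentiation by selective de-acylation instead of selective alkylation): Ac2O/pyridine gives (−)-epigallocatechin hexaacetate F9. Thiophenol and imidazole in NMP remove the most labile aryl acetate, that of the most acidic phenol, to give the 4′-hydroxy pentaacetate 3,5,7,3′,5′-penta-O-acetyl-(−)-epigallocatechin F10. TMSCHN2 in MeOH/toluene methylates the single free phenol under neutral conditions (no acyl migration) to give 3,5,7,3′,5′-penta-O-acetyl-4′-O-methyl-(−)-epigallocatechin F11. K2CO3/MeOH removes the five acetates to give 10.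

## Further compounds

F1 | step 8 | 3,5,7,4′-tetra-O-benzyl-(−)-epiafzelechin | C1c2c(OCc3ccccc3)cc(OCc3ccccc3)cc2O[C@H](c2ccc(OCc3ccccc3)cc2)[C@@H]1OCc1ccccc1
F2 | step 9 | 3,5,7,4′-tetra-O-benzyl-4β-(benzylsulfanyl)epiafzelechin | c1ccccc1CS[C@H]1c2c(OCc3ccccc3)cc(OCc3ccccc3)cc2O[C@H](c2ccc(OCc3ccccc3)cc2)[C@@H]1OCc1ccccc1
F3 | step 10 | 3,5,7,4′-tetra-O-benzyl-epiafzelechin-(4β→8)-3,5,7,4′-tetra-O-benzyl-4β-(benzylsulfanyl)epiafzelechin | c1ccccc1CS[C@H]1c2c(OCc3ccccc3)cc(OCc3ccccc3)c([C@H]3c4c(OCc5ccccc5)cc(OCc5ccccc5)cc4O[C@H](c4ccc(OCc5ccccc5)cc4)[C@@H]3OCc3ccccc3)c2O[C@H](c2ccc(OCc3ccccc3)cc2)[C@@H]1OCc1ccccc1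
F4 | step 3 | rac-cis-2-[4-(benzyloxy)phenyl]-3-(diethoxymethyl)oxirane (both enantiomers) | CCOC(OCC)[C@H]1O[C@H]1c1ccc(OCc2ccccc2)cc1.CCOC(OCC)[C@@H]1O[C@@H]1c1ccc(OCc2ccccc2)cc1
F5 | step 3 | rac-syn-3-[3,5-bis(benzyloxy)phenoxy]-3-[4-(benzyloxy)phenyl]-1,1-diethoxypropan-2-ol (both enantiomers) | CCOC(OCC)[C@@H](O)[C@H](Oc1cc(OCc2ccccc2)cc(OCc2ccccc2)c1)c1ccc(OCc2ccccc2)cc1.CCOC(OCC)[C@H](O)[C@@H](Oc1cc(OCc2ccccc2)cc(OCc2ccccc2)c1)c1ccc(OCc2ccccc2)cc1
F6 | step 4 | (2S,3R)-3-(allyloxy)-3-[4-(benzyloxy)phenyl]-1,1-diethoxypropan-2-ol | CCOC(OCC)[C@@H](O)[C@H](OCC=C)c1ccc(OCc2ccccc2)cc1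
F7 | step 4 | 1-[(1R,2S)-1-(allyloxy)-2-(benzyloxy)-3,3-diethoxypropyl]-4-(benzyloxy)benzene | CCOC(OCC)[C@@H](OCc1ccccc1)[C@H](OCC=C)c1ccc(OCc2ccccc2)cc1
F8 | step 4 | (1R,2S)-2-(benzyloxy)-1-[4-(benzyloxy)phenyl]-3,3-diethoxypropan-1-ol | CCOC(OCC)[C@@H](OCc1ccccc1)[C@H](O)c1ccc(OCc2ccccc2)cc1
F9 | step 6 | (−)-epigallocatechin hexaacetate | CC(=O)Oc1c(OC(C)=O)cc([C@H]2Oc3c(c(OC(C)=O)cc(OC(C)=O)c3)C[C@H]2OC(C)=O)cc1OC(C)=O
F10 | step 6 | 3,5,7,3′,5′-penta-O-acetyl-(−)-epigallocatechin (4′-OH free) | Oc1c(OC(C)=O)cc([C@H]2Oc3c(c(OC(C)=O)cc(OC(C)=O)c3)C[C@H]2OC(C)=O)cc1OC(C)=O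
F11 | step 6 | 3,5,7,3′,5′-penta-O-acetyl-4′-O-methyl-(−)-epigallocatechin | COc1c(OC(C)=O)cc([C@H]2Oc3c(c(OC(C)=O)cc(OC(C)=O)c3)C[C@H]2OC(C)=O)cc1OC(C)=O
A1 | alternative 1 | (−)-epiafzelechin | C1c2c(O)cc(O)cc2O[C@H](c2ccc(O)cc2)[C@@H]1O
A2 | alternative 1 | 3-O-acetyl-5,7,4′-tri-O-benzyl-4β-(2-ethoxyethoxy)epiafzelechin | CCOCCO[C@H]1c2c(OCc3ccccc3)cc(OCc3ccccc3)cc2O[C@H](c2ccc(OCc3ccccc3)cc2)[C@@H]1OC(C)=O
A3 | alternative 2 | (2R,3S)-cis-3,5,7-tris(benzyloxy)-2-[4-(benzyloxy)phenyl]chroman-4-one | O=C1c2c(OCc3ccccc3)cc(OCc3ccccc3)cc2O[C@H](c2ccc(OCc3ccccc3)cc2)[C@@H]1OCc1ccccc1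
A4 | alternative 3 | 3,5,7-tris(benzyloxy)-2-[4-(benzyloxy)phenyl]chromenylium chloride | [o+]1c(-c2ccc(OCc3ccccc3)cc2)c(OCc2ccccc2)cc2c(OCc3ccccc3)cc(OCc3ccccc3)cc12.[Cl-]
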